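The synthesis rests on cutting the pyrrolidine ring (lactam N, its three CH2 groups, quaternary aminal carbon C-10) into a C–N–C azomethine ylide and ethylene. The key step exploits two features of this ring: its CH2–CH2 edge is unsubstituted, and its N lies between a bare CH2 and the fully substituted C-10. In one pot an α-keto ester, (trimethylsilyl)methylamine and phenyl vinyl sulfone (ethylene surrogate) are merged under chiral Cu(I) catalysis. This forms both ring C–C bonds and sets C-10. The precursor is an acyclic N-(silylmethyl) ketimine. Its ester becomes the urea N on C-10 (Curtius), and its acetal becomes the aminal CH C-6, which closes both remaining rings at the end.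

Key step: step 3

Assumption: the route is written for the enantiomer of DTBM-Segphos that delivers the (2R)-pyrrolidine; both hands of the ligand are equally available.

Step 1
Reactants: 1 3,3-diethoxyprop-1-yne
Product: 2 1-bromo-3,3-diethoxyprop-1-yne
Conditions: NBS, AgNO3 (cat.), acetone, rt
Reagents that add atoms: N-bromosuccinimide, O=C1CCC(=O)N1Br
Why: Silver-acetylide-mediated electrophilic bromination of a terminal alkyne runs under neutral conditions that leave the acetal untouched.

Step 2
Reactants: 2 1-bromo-3,3-diethoxyprop-1-yne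
Product: 3 methyl 3,3-diethoxy-2-oxopropanoate
Conditions: KMnO4, NaHCO3, MgSO4, MeOH/H2O, 0 °C
Reagents that add atoms: potassium permanganate, [K+].[O-][Mn](=O)(=O)=O; methanol, CO
Why: Permanganate oxidation of a 1-bromoalkyne gives the α-keto acyl bromide, which methanol intercepts as the α-keto ester under buffered conditions that spare the acetal.

Step 3
Reactants: 3 methyl 3,3-diethoxy-2-oxopropanoate; 4 (trimethylsilyl)methanamine; 5 phenyl vinyl sulfone
Product: 7 methyl (2R,4R)-2-(diethoxymethyl)-4-(phenylsulfonyl)pyrrolidine-2-carboxylate, via methyl 3,3-diethoxy-2-{[(trimethylsilyl)methyl]imino}propanoate 6 (not isolated)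
Conditions: 3 + 4, 4 Å MS, toluene, 0 °C → rt; then 5, [Cu(MeCN)4]PF6 (5 mol %), DTBM-Segphos (5.5 mol %, enantiomer giving the (2R) product), Et3N (20 mol %), rt; aq NaHCO3 work-up
Reagents that add atoms: none
Why: Condensation gives ketimine 6, whose imine N and ester C=O chelate the Cu(I)–bisphosphine, and loss of the silyl group from the activated N–CH2–Si unit then gives an N-metallated azomethine ylide with a bare CH2 terminus and an ester-stabilised, fully substituted terminus. The ylide adds across the vinyl sulfone in an asynchronous [3+2] cycloaddition in which the enolate-like carbon bonds to the β-CH2 of the sulfone and the α-sulfonyl carbon bonds to the CH2=N terminus, so both C–C bonds of the pyrrolidine form in one operation. The closest known reaction type is the Cu(I)-catalysed asymmetric 1,3-dipolar cycloaddition of α-silylimines of α-keto esters with activated alkenes, which gives 5-unsubstituted α-quaternary prolinates. The single ring is closed by a suprafacial [π4s+π2s] cycloaddition (stepwise limit: Michael addition followed by 5-endo-trig Mannich closure, as is usual for metallo-ylides). The quaternary centre C-2 (future C-10) is controlled by the ligand, which blocks one face of the planar chelated ylide, whereas the sulfonyl-bearing C-4 (drawn R) follows from the exo approach and is erased in step 4. The step needs regioselectivity, secured by the match of the nucleophilic ester-bearing terminus with the electrophilic β-carbon, and chemoselectivity against aza-Michael addition of 4, secured by adding 5 only after 4 has been consumed.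

Step 4
Reactants: 7 methyl (2R,4R)-2-(diethoxymethyl)-4-(phenylsulfonyl)pyrrolidine-2-carboxylate
Product: 8 methyl (2R)-2-(diethoxymethyl)pyrrolidine-2-carboxylate
Conditions: Mg turnings, MeOH, rt
Reagents that add atoms: none
Why: Reductive desulfonylation by single-electron transfer from magnesium cleaves the alkyl C–SO2Ph bond and protonates the carbanion, which unmasks the ethylene-derived CH2–CH2 edge before any C–Br bond is present and cannot touch the quaternary centre.

Step 5
Reactants: 8 methyl (2R)-2-(diethoxymethyl)pyrrolidine-2-carboxylate; 9 4,5-dibromo-1H-pyrrole-2-carboxylic acid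
Product: 11 methyl (2R)-1-(4,5-dibromo-1H-pyrrole-2-carbonyl)-2-(diethoxymethyl)pyrrolidine-2-carboxylate, via 4,5-dibromo-1H-pyrrole-2-carbonyl chloride 10 (not isolated)
Conditions: 9, (COCl)2, DMF (cat.), CH2Cl2, rt, evaporate; then 8, Et3N, DMAP (cat.), CH2Cl2, 0 °C → reflux
Reagents that add atoms: none
Why: N-acylation with the acid chloride, the most reactive acyl donor for the hindered α-quaternary amine, brings in the complete dibromopyrrole so that no late bromination is needed.

Step 6
Reactants: 11 methyl (2R)-1-(4,5-dibromo-1H-pyrrole-2-carbonyl)-2-(diethoxymethyl)pyrrolidine-2-carboxylate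
Product: 12 (2R)-1-(4,5-dibromo-1H-pyrrole-2-carbonyl)-2-(diethoxymethyl)pyrrolidine-2-carboxylic acid
Conditions: LiOH, THF/MeOH/H2O, 50 °C; then aq KHSO4 to pH 4, 0 °C
Reagents that add atoms: lithium hydroxide, [Li+].[OH-]
Why: Saponification (BAc2) of the hindered methyl ester should be helped by the neighbouring pyrrolide N, which can relay the acyl group through a hydrolytically labile N-acylpyrrole, while the quaternary centre cannot epimerise and the acetal is inert to base.

Step 7
Reactants: 12 (2R)-1-(4,5-dibromo-1H-pyrrole-2-carbonyl)-2-(diethoxymethyl)pyrrolidine-2-carboxylic acid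
Product: 15 1-[(2R)-1-(4,5-dibromo-1H-pyrrole-2-carbonyl)-2-(diethoxymethyl)pyrrolidin-2-yl]urea, via (2R)-1-(4,5-dibromo-1H-pyrrole-2-carbonyl)-2-(diethoxymethyl)pyrrolidine-2-carbonyl azide 13 (not isolated), via (4,5-dibromo-1H-pyrrol-2-yl)[(2S)-2-(diethoxymethyl)-2-isocyanatopyrrolidin-1-yl]methanone 14 (not isolated)
Conditions: DPPA, Et3N, toluene, rt → 70 °C; then NH3 (0.5 M in dioxane), 0 °C
Reagents that add atoms: diphenylphosphoryl azide, [N-]=[N+]=NP(=O)(Oc1ccccc1)Oc1ccccc1; ammonia, N
Why: In the Curtius rearrangement the acyl azide loses N2 with a 1,2-shift of the quaternary carbon under strict retention (only the CIP descriptor of 14 changes), and ammonia captures the isocyanate as the primary urea, which places the second nitrogen on C-10.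

Step 8
Reactants: 15 1-[(2R)-1-(4,5-dibromo-1H-pyrrole-2-carbonyl)-2-(diethoxymethyl)pyrrolidin-2-yl]urea
Product: 16 (6S,10R)-dibromophakellstatin
Conditions: TFA/CH2Cl2 (1:4), 0 °C → rt
Reagents that add atoms: none
Why: In a double amidoalkylation (N-acyliminium cyclisation) acid ionises the acetal, the terminal urea NH2 closes the imidazolidinone (5-exo-trig) and the pyrrole N–H closes the pyrazinone on the resulting cyclic N-acyliminium ion (6-exo-trig), and C-6 can only form with its H cis to the pyrrolidine CH2 on C-10 because the two new rings must be cis-fused, which gives (S).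

Compound list
1 | 3,3-diethoxyprop-1-yne | C#CC(OCC)OCC | starting material
2 | 1-bromo-3,3-diethoxyprop-1-yne | BrC#CC(OCC)OCC | intermediate
3 | methyl 3,3-diethoxy-2-oxopropanoate | CCOC(OCC)C(=O)C(=O)OC | intermediate
4 | (trimethylsilyl)methanamine | C[Si](C)(C)CN | starting material
5 | phenyl vinyl sulfone | C=CS(=O)(=O)c1ccccc1 | starting material
6 | methyl 3,3-diethoxy-2-{[(trimethylsilyl)methyl]imino}propanoate (C=N geometry not fixed) | CCOC(OCC)C(=NC[Si](C)(C)C)C(=O)OC | intermediate
7 | methyl (2R,4R)-2-(diethoxymethyl)-4-(phenylsulfonyl)pyrrolidine-2-carboxylate | CCOC(OCC)[C@@]1(C(=O)OC)C[C@@H](S(=O)(=O)c2ccccc2)CN1 | intermediate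
8 | methyl (2R)-2-(diethoxymethyl)pyrrolidine-2-carboxylate | CCOC(OCC)[C@@]1(C(=O)OC)CCCN1 | intermediate
9 | 4,5-dibromo-1H-pyrrole-2-carboxylic acid | OC(=O)c1cc(Br)c(Br)[nH]1 | starting material
10 | 4,5-dibromo-1H-pyrrole-2-carbonyl chloride | ClC(=O)c1cc(Br)c(Br)[nH]1 | intermediate
11 | methyl (2R)-1-(4,5-dibromo-1H-pyrrole-2-carbonyl)-2-(diethoxymethyl)pyrrolidine-2-carboxylate | CCOC(OCC)[C@@]1(C(=O)OC)CCCN1C(=O)c1cc(Br)c(Br)[nH]1 | intermediate
12 | (2R)-1-(4,5-dibromo-1H-pyrrole-2-carbonyl)-2-(diethoxymethyl)pyrrolidine-2-carboxylic acid | CCOC(OCC)[C@@]1(C(=O)O)CCCN1C(=O)c1cc(Br)c(Br)[nH]1 | intermediate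
13 | (2R)-1-(4,5-dibromo-1H-pyrrole-2-carbonyl)-2-(diethoxymethyl)pyrrolidine-2-carbonyl azide | CCOC(OCC)[C@@]1(C(=O)N=[N+]=[N-])CCCN1C(=O)c1cc(Br)c(Br)[nH]1 | intermediate
14 | (4,5-dibromo-1H-pyrrol-2-yl)[(2S)-2-(diethoxymethyl)-2-isocyanatopyrrolidin-1-yl]methanone | CCOC(OCC)[C@@]1(N=C=O)CCCN1C(=O)c1cc(Br)c(Br)[nH]1 | intermediate
15 | 1-[(2R)-1-(4,5-dibromo-1H-pyrrole-2-carbonyl)-2-(diethoxymethyl)pyrrolidin-2-yl]urea | CCOC(OCC)[C@@]1(NC(N)=O)CCCN1C(=O)c1cc(Br)c(Br)[nH]1 | intermediate
16 | (6S,10R)-dibromophakellstatin | O=C1N[C@H]2n3c(cc(Br)c3Br)C(=O)N3CCC[C@]23N1 | target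

Total step count: 8
Longest linear sequence: 8 steps (1 → 16); 4, 5 and 9 enter as purchased building blocks.

Steps most likely to fail

Risk 1 (step 3): The acetal-flanked, fully substituted ylide terminus may add only slowly to a singly activated alkene. Imine–enamine tautomerisation and an unligated background cycloaddition could then take over, and both conversion and facial selectivity would drop. The fallback sets out from 3, which is condensed with 4 to 6 as before. It replaces the ethylene surrogate by the far more electrophilic acetylene surrogate (E)-1,2-bis(phenylsulfonyl)ethene under control of the same ligand, again of the appropriate handedness. This should give methyl (2R,3S,4S)-2-(diethoxymethyl)-3,4-bis(phenylsulfonyl)pyrrolidine-2-carboxylate F1. Reductive elimination of both sulfonyl groups with Na(Hg)/Na2HPO4 in MeOH–THF should give methyl (2R)-2-(diethoxymethyl)-2,5-dihydro-1H-pyrrole-2-carboxylate F2. Hydrogenation (H2, Pd/C, MeOH) comes back to the route at 8.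

Risk 2 (step 8): Under acid the C-10 aminal may ionise with loss of urea, which would form an enamide and erase the stereochemical information. The pyrrole may also close irreversibly through C-3 instead of N. The fallback sets out from 15 and separates acetal cleavage from N–C bond formation. Near-neutral hydrolysis (LiBF4, wet MeCN) should stop at the spiro hemiaminal (5R)-6-(4,5-dibromo-1H-pyrrole-2-carbonyl)-4-hydroxy-1,3,6-triazaspiro[4.4]nonan-2-one F3. MsCl/Et3N in CH2Cl2 at −20 °C should eliminate the hemiaminal OH to the N-acylimine (5R)-6-(4,5-dibromo-1H-pyrrole-2-carbonyl)-1,3,6-triazaspiro[4.4]non-3-en-2-one F4. DBU should then add the pyrrolide nitrogen to the C=N bond on the only face within reach, which comes back to the route at 16.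

Risk 3 (step 7): The activated carboxyl group may be intercepted by the neighbouring pyrrole N–H before azide transfer. Prolonged heating with base may also let the same N–H capture the isocyanate. The fallback sets out from 11 and builds this N–H participation into the plan. NaH in THF should close the tricyclic dibromo-dipyrrolo[1,2-a:1',2'-d]pyrazine-5,10-dione that carries the diethoxymethyl group at the (R)-configured ring-fusion carbon F5. Ammonia in MeOH should open its activated N-acylpyrrole bond to (2R)-1-(4,5-dibromo-1H-pyrrole-2-carbonyl)-2-(diethoxymethyl)pyrrolidine-2-carboxamide F6. A Hofmann rearrangement with PhI(OAc)2 in MeCN followed by ammonia passes through 14 and comes back to the route at 15.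

Further compounds
F1 | step 3 | methyl (2R,3S,4S)-2-(diethoxymethyl)-3,4-bis(phenylsulfonyl)pyrrolidine-2-carboxylate | CCOC(OCC)[C@@]1(C(=O)OC)[C@H](S(=O)(=O)c2ccccc2)[C@@H](S(=O)(=O)c2ccccc2)CN1
F2 | step 3 | methyl (2R)-2-(diethoxymethyl)-2,5-dihydro-1H-pyrrole-2-carboxylate | CCOC(OCC)[C@@]1(C(=O)OC)C=CCN1
F3 | step 8 | (5R)-6-(4,5-dibromo-1H-pyrrole-2-carbonyl)-4-hydroxy-1,3,6-triazaspiro[4.4]nonan-2-one (C-4 epimers) | O=C1NC(O)[C@]2(CCCN2C(=O)c2cc(Br)c(Br)[nH]2)N1
F4 | step 8 | (5R)-6-(4,5-dibromo-1H-pyrrole-2-carbonyl)-1,3,6-triazaspiro[4.4]non-3-en-2-one | O=C1N=C[C@]2(CCCN2C(=O)c2cc(Br)c(Br)[nH]2)N1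
F5 | step 7 | tricyclic dibromo-dipyrrolo[1,2-a:1',2'-d]pyrazine-5,10-dione with the diethoxymethyl group at the (R)-configured ring-fusion carbon | CCOC(OCC)[C@@]12CCCN1C(=O)c1cc(Br)c(Br)n1C2=O
F6 | step 7 | (2R)-1-(4,5-dibromo-1H-pyrrole-2-carbonyl)-2-(diethoxymethyl)pyrrolidine-2-carboxamide | CCOC(OCC)[C@@]1(C(N)=O)CCCN1C(=O)c1cc(Br)c(Br)[nH]1
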